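Ring C (C8, C9, C11–C14, cleistanthane numbering) is disconnected across C13=C14. The conjugated C13=C14–C15=C16 diene, the ring alkene plus the 14-vinyl group, is the signature of a ring-closing enyne metathesis, and the C12 carbonyl lets the first-formed cyclohexadienone aromatise. One operation thus closes ring C on a preformed ring B, creates the vinyl group by CH2 transfer and delivers the pentasubstituted phenol. The precursor is a monocyclic 2-ethynylcyclohexene carrying a CH2C(O)C(CH3)=CH2 arm. Ring B comes from asymmetric conjugate addition and Michael alkylation of 2-methylcyclohexenone; the 8-hydroperoxide is installed last by singlet-oxygen dearomatisation of the phenol.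

Key step: step 7

Remark: ring B = C5–C10 (C5 bears isopropenyl, C10 is quaternary), ring C = C8, C9, C11 (CH), C12 (C=O), C13 (C–CH3), C14 (C–vinyl), C15/C16 = vinyl; the target is (5R,8R,10R). Assumption: the sense of induction of the chiral ligand in step 1 is assigned on the first run and the antipode that gives the 3S ketone is used.

Step 1
Reactants: 1 2-methylcyclohex-2-en-1-one; 2 isopropenylmagnesium bromide (prop-1-en-2-ylmagnesium bromide, THF solution)
Product: 4 (2R,3S)-2-methyl-3-(prop-1-en-2-yl)cyclohexan-1-one (trans), via magnesium enolate 3 (not isolated)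
Conditions: Cu(OTf)2 (3 mol%), chiral NHC ligand from its imidazolinium salt (4 mol%), Et2O, −30 °C; then sat. aq NH4Cl
Reagents that add atoms: none
Why: Copper-catalysed asymmetric conjugate addition of a Grignard reagent to an α-substituted cyclic enone, in which the chiral NHC–Cu complex delivers the isopropenyl group to one face of C3 (3S here, C5 of the target) and protonation of the enolate gives the more stable trans ketone, whose C2 configuration is irrelevant because C2 is re-enolised in step 2.

Step 2
Reactants: 4 (2R,3S)-2-methyl-3-(prop-1-en-2-yl)cyclohexan-1-one; 5 methyl acrylate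
Product: 6 methyl 3-[(1R,6R)-1-methyl-2-oxo-6-(prop-1-en-2-yl)cyclohexyl]propanoate
Conditions: methyl acrylate (1.2 equiv), t-BuOK (0.15 equiv), t-BuOH/THF, 0 °C
Reagents that add atoms: none
Why: Base-catalysed Michael addition through the more substituted (thermodynamic) enolate, with the acrylate approaching anti to the neighbouring isopropenyl group, so that the propanoate arm ends trans and the methyl cis to isopropenyl and the quaternary centre C10 is set as R.

Step 3
Reactants: 6 methyl 3-[(1R,6R)-1-methyl-2-oxo-6-(prop-1-en-2-yl)cyclohexyl]propanoate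
Product: 8 methyl 3-[(1R,6R)-2-bromo-3-formyl-1-methyl-6-(prop-1-en-2-yl)cyclohex-2-en-1-yl]propanoate, via iminium bromide 7 (not isolated)
Conditions: PBr3 (2.5 equiv), DMF (3 equiv), CHCl3, 0 °C to rt; then ice-water, NaHCO3
Reagents that add atoms: N,N-dimethylformamide, CN(C)C=O; phosphorus tribromide, BrP(Br)Br; water, O
Why: Vilsmeier–Haack–Arnold bromoformylation of a ketone, in which the quaternary C10 allows enolisation only towards C8 so that the formyl carbon enters at C8 and bromide at C9, while the hindered 1,1-disubstituted alkene and the ester are not expected to react at or below room temperature and the iminium salt is hydrolysed to the aldehyde on work-up.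

Step 4
Reactants: 8 methyl 3-[(1R,6R)-2-bromo-3-formyl-1-methyl-6-(prop-1-en-2-yl)cyclohex-2-en-1-yl]propanoate
Product: 9 methyl 3-[(1R,6R)-2-bromo-3-ethynyl-1-methyl-6-(prop-1-en-2-yl)cyclohex-2-en-1-yl]propanoate
Conditions: TMSCHN2 (1.3 equiv), LDA (1.3 equiv), THF, −78 °C to 0 °C; then H2O
Reagents that add atoms: (trimethylsilyl)diazomethane, C[Si](C)(C)C=[N+]=[N-]
Why: Colvin alkyne synthesis, in which the lithiated silyldiazomethane adds only to the aldehyde at −78 °C, Peterson-type loss of silanolate and N2 gives an alkylidene carbene whose 1,2-hydrogen shift furnishes the terminal alkyne, and the absence of alkoxide avoids addition–elimination at the β-bromide.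

Step 5
Reactants: 10 3-methylbut-3-en-2-one
Product: 11 trimethyl[(3-methylbuta-1,3-dien-2-yl)oxy]silane
Conditions: TMSOTf (1.1 equiv), Et3N (1.3 equiv), Et2O, 0 °C
Reagents that add atoms: trimethylsilyl trifluoromethanesulfonate, C[Si](C)(C)OS(=O)(=O)C(F)(F)F
Why: Silyl enol ether formation by soft enolisation, which can give only one product because the methyl group is the sole enolisable position of this enone.

Step 6
Reactants: 9 methyl 3-[(1R,6R)-2-bromo-3-ethynyl-1-methyl-6-(prop-1-en-2-yl)cyclohex-2-en-1-yl]propanoate; 11 trimethyl[(3-methylbuta-1,3-dien-2-yl)oxy]silane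
Product: 13 methyl 3-[(1R,6R)-3-ethynyl-1-methyl-2-(3-methyl-2-oxobut-3-en-1-yl)-6-(prop-1-en-2-yl)cyclohex-2-en-1-yl]propanoate, via tin enolate 12 (not isolated)
Conditions: Pd2(dba)3 (2.5 mol%), P(t-Bu)3 (10 mol%), Bu3SnF (1.2 equiv), toluene, 80 °C
Reagents that add atoms: none
Why: Palladium-catalysed α-alkenylation of a ketone through its tin enolate (Migita-type enolate cross-coupling), in which fluoride exchange turns the silyl enol ether into the tin enolate, this transmetalates through its CH2 terminus to the alkenylpalladium bromide, and reductive elimination forms the C9–C11 bond under neutral, copper- and amine-free conditions that should leave the alkyne C–H untouched.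

Step 7
Reactants: 13 methyl 3-[(1R,6R)-3-ethynyl-1-methyl-2-(3-methyl-2-oxobut-3-en-1-yl)-6-(prop-1-en-2-yl)cyclohex-2-en-1-yl]propanoate
Product: 15 methyl 3-[(1R,2R)-5-ethenyl-7-hydroxy-1,6-dimethyl-2-(prop-1-en-2-yl)-1,2,3,4-tetrahydronaphthalen-1-yl]propanoate, via cyclohexadienone 14 (not isolated)
Conditions: Hoveyda–Grubbs second-generation catalyst with N,N'-di(o-tolyl) NHC (10 mol%), ethylene (1 atm), toluene (0.01 M), 80 °C
Reagents that add atoms: none
Why: Ring-closing enyne metathesis followed by keto–enol tautomerisation, the closest known reaction type being the enyne-metathesis route to 3-vinylphenols. A ruthenium methylidene adds to the terminal alkyne to give the vinylcarbene at C14, which closes onto the 1,1-disubstituted enone alkene, forming C13=C14 and passing the alkene CH2 (C16) to C15 as the vinyl group; the ethylene-mediated sequence (alkyne–ethylene cross-metathesis, then diene ring closure) gives the same product. Ring C is closed in the 6-exo mode of the 1,7-enyne, since the endo mode would require a seven-membered ring. The 2,4-cyclohexadienone tautomerises at once to the phenol, which makes the sequence irreversible, and no stereocentre is created. The step needs chemoselectivity against the C5 isopropenyl group and against alkyne oligomerisation: the isopropenyl group is shielded by the quaternary C10 and could reach C14 only through an anti-Bredt bicycle, and high dilution under ethylene suppresses oligomerisation and cross-metathesis of the product vinyl group. The demanding event is formation of the tetrasubstituted C13=C14 bond, for which the o-tolyl NHC catalyst made for hindered olefins is chosen.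

Step 8
Reactants: 15 methyl 3-[(1R,2R)-5-ethenyl-7-hydroxy-1,6-dimethyl-2-(prop-1-en-2-yl)-1,2,3,4-tetrahydronaphthalen-1-yl]propanoate
Product: 16 trigonochinene C, methyl 3-[(1R,2R,4aR)-5-ethenyl-4a-hydroperoxy-1,6-dimethyl-7-oxo-2-(prop-1-en-2-yl)-1,2,3,4,4a,7-hexahydronaphthalen-1-yl]propanoate
Conditions: O2, tetraphenylporphyrin (1 mol%), white LED, CHCl3, 0 °C, stopped before full conversion
Reagents that add atoms: dioxygen (singlet, formed by sensitisation), O=O
Why: Singlet-oxygen para-oxygenation of a 4-alkylphenol (formal [4+2] or ene-type addition across C8 and C12) gives the 4-hydroperoxycyclohexa-2,5-dienone, the electron-rich phenol should react far faster than the vinyl and isopropenyl groups, and O2 is expected to add to C8 axially, anti to the pseudoaxial C7–H of the half-chair with equatorial isopropenyl (the face syn to the C10 methyl and anti to the propanoate arm), so that ring B becomes a chair and C8 is R.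

Compound list
1 | 2-methylcyclohex-2-en-1-one | CC1=CCCCC1=O | starting material
2 | isopropenylmagnesium bromide | CC(=C)[Mg]Br | starting material
3 | bromomagnesium (3R)-2-methyl-3-(prop-1-en-2-yl)cyclohex-1-en-1-olate (same spatial arrangement at C3 as in 4) | Br[Mg]OC1=C(C)[C@@H](C(C)=C)CCC1 | intermediate (not isolated)
4 | (2R,3S)-2-methyl-3-(prop-1-en-2-yl)cyclohexan-1-one | O=C1CCC[C@H](C(=C)C)[C@H]1C | intermediate
5 | methyl acrylate | C=CC(=O)OC | starting material
6 | methyl 3-[(1R,6R)-1-methyl-2-oxo-6-(prop-1-en-2-yl)cyclohexyl]propanoate | O=C1CCC[C@H](C(=C)C)[C@@]1(C)CCC(=O)OC | intermediate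
7 | N-{[(3R,4R)-2-bromo-3-(3-methoxy-3-oxopropyl)-3-methyl-4-(prop-1-en-2-yl)cyclohex-1-en-1-yl]methylidene}-N-methylmethanaminium bromide | BrC1=C(C=[N+](C)C)CC[C@H](C(=C)C)[C@@]1(C)CCC(=O)OC.[Br-] | intermediate (not isolated)
8 | methyl 3-[(1R,6R)-2-bromo-3-formyl-1-methyl-6-(prop-1-en-2-yl)cyclohex-2-en-1-yl]propanoate | BrC1=C(C=O)CC[C@H](C(=C)C)[C@@]1(C)CCC(=O)OC | intermediate
9 | methyl 3-[(1R,6R)-2-bromo-3-ethynyl-1-methyl-6-(prop-1-en-2-yl)cyclohex-2-en-1-yl]propanoate | BrC1=C(C#C)CC[C@H](C(=C)C)[C@@]1(C)CCC(=O)OC | intermediate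
10 | 3-methylbut-3-en-2-one | CC(=O)C(C)=C | starting material
11 | trimethyl[(3-methylbuta-1,3-dien-2-yl)oxy]silane | C=C(C)C(=C)O[Si](C)(C)C | intermediate
12 | tributyl[(3-methylbuta-1,3-dien-2-yl)oxy]stannane (tin enolate) | C=C(C)C(=C)O[Sn](CCCC)(CCCC)CCCC | intermediate (not isolated)
13 | methyl 3-[(1R,6R)-3-ethynyl-1-methyl-2-(3-methyl-2-oxobut-3-en-1-yl)-6-(prop-1-en-2-yl)cyclohex-2-en-1-yl]propanoate | C=C(C)C(=O)CC1=C(C#C)CC[C@H](C(=C)C)[C@@]1(C)CCC(=O)OC | intermediate
14 | methyl 3-[(1R,2R)-5-ethenyl-1,6-dimethyl-7-oxo-2-(prop-1-en-2-yl)-1,2,3,4,7,8-hexahydronaphthalen-1-yl]propanoate | C=CC1=C(C)C(=O)CC2=C1CC[C@H](C(=C)C)[C@@]2(C)CCC(=O)OC | intermediate (not isolated)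
15 | methyl 3-[(1R,2R)-5-ethenyl-7-hydroxy-1,6-dimethyl-2-(prop-1-en-2-yl)-1,2,3,4-tetrahydronaphthalen-1-yl]propanoate | C=Cc1c(C)c(O)cc2c1CC[C@H](C(=C)C)[C@@]2(C)CCC(=O)OC | intermediate
16 | trigonochinene C, methyl 3-[(1R,2R,4aR)-5-ethenyl-4a-hydroperoxy-1,6-dimethyl-7-oxo-2-(prop-1-en-2-yl)-1,2,3,4,4a,7-hexahydronaphthalen-1-yl]propanoate | C=CC1=C(C)C(=O)C=C2[C@]1(OO)CC[C@H](C(=C)C)[C@@]2(C)CCC(=O)OC | target

Total step count: 8. Longest linear sequence: 7 (steps 1, 2, 3, 4, 6, 7, 8; step 5 prepares the coupling partner).

Steps most likely to fail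

Step 7. The ruthenium vinylcarbene may fail to engage the electron-poor, 1,1-disubstituted enone alkene, so that formation of the tetrasubstituted olefin is outrun by alkyne oligomerisation or catalyst decay. The fallback sets out from 13 and comes back at 15; it closes the ring one oxidation level lower on an electron-rich ene partner and aromatises by oxidation afterwards. Luche reduction of 13 (NaBH4, CeCl3·7H2O, MeOH, −40 °C) should give methyl 3-[(1R,6R)-3-ethynyl-2-(2-hydroxy-3-methylbut-3-en-1-yl)-1-methyl-6-(prop-1-en-2-yl)cyclohex-2-en-1-yl]propanoate F1 as a mixture of carbinol epimers. Its allylic hydroxyl activates the alkene towards the carbene, and enyne metathesis under ethylene (same catalyst, toluene, 60 °C) should give methyl 3-[(1R,2R)-5-ethenyl-7-hydroxy-1,6-dimethyl-2-(prop-1-en-2-yl)-1,2,3,4,7,8-hexahydronaphthalen-1-yl]propanoate F2, kept free of acid to avoid dehydration to the arene. Oxidation of the allylic alcohol with MnO2 (CH2Cl2, rt) should give dienone 14, which tautomerises to 15.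

Step 6. Transmetalation at the alkenylpalladium centre next to the quaternary carbon may be slow enough for the free alkyne C–H to take part (stannylation, alkynyl coupling, oligomerisation). The fallback sets out from 9 and comes back at 13; it masks the alkyne before the coupling. Silylation of 9 (TMSOTf, Et3N, Zn(OTf)2 cat., CH2Cl2, rt) should give methyl 3-[(1R,6R)-2-bromo-1-methyl-6-(prop-1-en-2-yl)-3-[(trimethylsilyl)ethynyl]cyclohex-2-en-1-yl]propanoate F3. The same tin-enolate coupling with 11 should give methyl 3-[(1R,6R)-1-methyl-2-(3-methyl-2-oxobut-3-en-1-yl)-6-(prop-1-en-2-yl)-3-[(trimethylsilyl)ethynyl]cyclohex-2-en-1-yl]propanoate F4. Silver-catalysed protodesilylation (AgNO3 cat., acetone/H2O, rt) should return 13.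

Step 8. Facial selectivity at C8 may be poor (attack syn to the propanoate arm would give the C8 epimer), and the ene reaction of the isopropenyl group or cycloaddition at the styrene unit may compete. The fallback sets out from 15 and ends at 16 without a new compound: autoxidation of the potassium phenolate with ground-state oxygen (t-BuOK, O2, THF/t-BuOH, −40 °C, then AcOH). This is a radical pathway through the phenoxyl radical with a late, product-like oxygen capture at C8 that should favour the chair hydroperoxide with equatorial isopropenyl, and the alkenes do not react with triplet oxygen.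

Further compounds
F1 | step 7 | methyl 3-[(1R,6R)-3-ethynyl-2-(2-hydroxy-3-methylbut-3-en-1-yl)-1-methyl-6-(prop-1-en-2-yl)cyclohex-2-en-1-yl]propanoate (carbinol epimers) | C=C(C)C(O)CC1=C(C#C)CC[C@H](C(=C)C)[C@@]1(C)CCC(=O)OC
F2 | step 7 | methyl 3-[(1R,2R)-5-ethenyl-7-hydroxy-1,6-dimethyl-2-(prop-1-en-2-yl)-1,2,3,4,7,8-hexahydronaphthalen-1-yl]propanoate (C7 epimers) | C=CC1=C(C)C(O)CC2=C1CC[C@H](C(=C)C)[C@@]2(C)CCC(=O)OC
F3 | step 6 | methyl 3-[(1R,6R)-2-bromo-1-methyl-6-(prop-1-en-2-yl)-3-[(trimethylsilyl)ethynyl]cyclohex-2-en-1-yl]propanoate | BrC1=C(C#C[Si](C)(C)C)CC[C@H](C(=C)C)[C@@]1(C)CCC(=O)OC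
F4 | step 6 | methyl 3-[(1R,6R)-1-methyl-2-(3-methyl-2-oxobut-3-en-1-yl)-6-(prop-1-en-2-yl)-3-[(trimethylsilyl)ethynyl]cyclohex-2-en-1-yl]propanoate | C=C(C)C(=O)CC1=C(C#C[Si](C)(C)C)CC[C@H](C(=C)C)[C@@]1(C)CCC(=O)OC
F0 | step 8 | none | none
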